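Temperature opened the meeting. The flasks dusk, midnight, spring and dawn share one charge, [starting material] = 0.84 M, and one time, 4.0 h, and they differ in temperature.

| flask | starting material | temperature | remark | time |
|---|---|---|---|---|
| north-west | 1.2 M | 52 °C | run made earlier |  |
| west | 1.8 M | 102 °C | run made earlier |  |
| dusk | 0.84 M | 90 °C |  | 4.0 h |
| midnight | 0.84 M | 120 °C |  | 4.0 h |
| spring | 0.84 M | 60 °C |  | 4.0 h |
| dawn | 0.84 M | 30 °C |  | 4.0 h |

- which flask leads in amount of product, in percent of the starting material charged ("all alike" within 1.5 percentage points) (dusk / midnight / spring / dawn / all alike)
- how much product is there at the end, in percent of the starting material charged: dusk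
- how much product is there at the end, in percent of the starting material charged: midnight
- how much product is there at the end, in percent of the starting material charged: spring
- how much product is there at the end, in percent of the starting material charged: dawn

- north-west (time / h: product / %, starting material / %): 1.50: 0, 100.5; 4.00: 0, 100.4; 8.00: 0.2, 98.3; 20.0: 0, 98.5
- west (time / min: product / %, starting material / %): 8.00: 0.8, 96.3; 20.0: 2.4, 92.1; 40.0: 3.6, 84.0; 90.0: 8.3, 68.5

(each reading ± 0.5 percentage points)

- steps that have been proposed: starting material + 2 product -> 3 product; starting material -> product; starting material <-> dormant form

The first speaker took the north-west run at 52 °C, where product read 0% after 20.0 h, and so expected little from the cold flasks. The second took the west run at 102 °C. After 90.0 min starting material stood at 68.5% and product at 8.3%, so 31 percentage points had been lost and product held 26.3% of that loss. At 40.0 min the same division gave 22.5%, which she called close, given a scatter of 0.5 points on each reading. She proposed to carry this product share, the product formed per starting material lost, or selectivity, to the hotter flask. She argued that the remainder of the loss must sit as dormant form, since the two readings summed to 76.8%.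

The third speaker counted half-lives. The west loss ran at 0.252 h⁻¹, a half-life of 2.75 h, so 4.0 h at 102 °C is 1.45 half-lives, and midnight is hotter at 120 °C. He reckoned that at full conversion of midnight's starting material its product would end near the share itself, 26.3% of the charge.

The forecast named midnight as the leader, with 34% there, 6% in dusk, 0.2% in spring and 0% in dawn. For midnight it held the yield “limited by selectivity, about 30%, plus any return from the dormant form”. Its midnight figure stands 7.7 points above the meeting's reckoning.

Midnight leads, as forecast, and ends at 44.1% of the charge, 10 points above the forecast, while dusk ends at 4.97%, spring at 0.131% and dawn at 0%.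

    starting material + 2 product → 3 product (k = 2.00 × 10⁻⁴ L² mol⁻² s⁻¹, Ea = 82.0 kJ mol⁻¹)
    starting material → product (k = 3.80 × 10⁻⁶ s⁻¹, Ea = 125 kJ mol⁻¹)
    starting material ⇌ dormant form (K = 8.60, k = 1.40 × 10⁻⁵ s⁻¹, Ea = 129 kJ mol⁻¹, ΔH = −30.0 kJ mol⁻¹)
    (constants at 90 °C)

In midnight, between 2.00 h and 4.00 h, the dormant form fell from 59.2% to 48.6% while product rose from 28.3% to 44.1%. Midnight's product share of its loss, with dormant form counted as lost, ends at 47.6%, above the carried 26.3%. A neighbouring flask like midnight but kept at 95 °C has 64% of its charged starting material left, so the carried share gives 9.60% of the charge, and that flask holds 8.23%.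

The runs are calculated with constants of no real substance, noise included.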